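**Plan**

- Retrosynthetic cuts, in order: (a) the CH2–CH2 bond next to the central secondary nitrogen of the spermidine bridge; (b) the two amide C–N bonds; (c) the aryl–alkyne bond of a propiolamide (precursor of the Z-cinnamamide) and the C=C of the Z-acrylate on the quaternary carbon; (d) the aryl ether C–O bond of the dihydrofuran ring; (e) the cyclohexenone ring, by Diels–Alder disconnection.
- Enabling feature: the CH2 on the central nitrogen is an α-amino carbon, that is, the α-carbon of an N-alkylglycine. Carried as an N-Boc-glycine whose carboxyl is lost as CO2, it becomes a carbamate-stabilised radical exactly at the atom that must bond to the terminal CH2Br of an N-(3-bromopropyl) cinnamamide. The two Z-alkenes on the cis-fused hexahydrodibenzofuranone turn both arms to the same side.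
- Forward order: cyclohexene ring (Diels–Alder), dihydrofuran ring (oxa-Michael), Z-acrylate (Still–Gennari), Z-cinnamamide (Sonogashira, then Lindlar), amide to the glycine arm, and the 20-membered ring last, closed with extrusion of CO2.
- Stereochemistry: the quaternary carbon C9b comes from the catalyst-controlled Diels–Alder reaction; C4a is relayed from C9b because the five-membered ring can only fuse cis; both Z-alkenes are set kinetically (olefination, syn-hydrogenation) and are not exposed to light afterwards.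

Key step: step 16

Remark: the route is written for the enantiomer of the diol catalyst that gives the (1S,2S)-cycloadduct in step 4. Locants 4a and 9b refer to hexahydrodibenzofuran numbering (C9b quaternary, C4a the O-bearing CH).

**Route**

Step 1
Reactants: 1 1-(2-hydroxy-5-iodophenyl)ethan-1-one
Product: 2 1-[2-(tert-butyldimethylsilyloxy)-5-iodophenyl]ethan-1-one
Conditions: TBSCl, imidazole, DMAP (cat.), DMF, rt
Reagents that add atoms: tert-butyldimethylsilyl chloride CC(C)(C)[Si](C)(C)Cl
Why: O-silylation masks the phenol for the olefination, oxidation and cycloaddition and leaves a group that fluoride removes in step 5.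

Step 2
Reactants: 2 1-[2-(tert-butyldimethylsilyloxy)-5-iodophenyl]ethan-1-one
Product: 3 tert-butyl[4-iodo-2-(prop-1-en-2-yl)phenoxy]dimethylsilane
Conditions: Ph3PCH3Br, KOtBu, THF, 0 °C to rt
Reagents that add atoms: methyltriphenylphosphonium bromide C[P+](c1ccccc1)(c1ccccc1)c1ccccc1.[Br-]
Why: Wittig methylenation of the aryl methyl ketone with the non-stabilised ylide should give the 2-arylpropene; the aryl iodide and the aryl silyl ether are inert to the ylide.

Step 3
Reactants: 3 tert-butyl[4-iodo-2-(prop-1-en-2-yl)phenoxy]dimethylsilane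
Product: 4 2-[2-(tert-butyldimethylsilyloxy)-5-iodophenyl]prop-2-enal
Conditions: SeO2, 1,4-dioxane/H2O, 90 °C
Reagents that add atoms: selenium dioxide O=[Se]=O
Why: Selenium dioxide allylic oxidation (ene reaction, [2,3]-sigmatropic shift, further oxidation of the allylic alcohol) converts the only allylic methyl group into the aldehyde and gives the 2-arylacrolein.

Step 4
Reactants: 4 2-[2-(tert-butyldimethylsilyloxy)-5-iodophenyl]prop-2-enal; 5 (E)-3-(tert-butyldimethylsilyloxy)-N,N-dimethylbuta-1,3-dien-1-amine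
Product: 6 (1S,2S)-2-(dimethylamino)-4-(tert-butyldimethylsilyloxy)-1-[2-(tert-butyldimethylsilyloxy)-5-iodophenyl]cyclohex-3-ene-1-carbaldehyde
Conditions: trans-α,α,α',α'-tetra(1-naphthyl)-2,2-dimethyl-1,3-dioxolane-4,5-dimethanol (20 mol%, enantiomer chosen for the configuration of 6), 4 Å sieves, toluene, −78 to −40 °C
Reagents that add atoms: none
Why: Hydrogen-bond-catalysed Diels–Alder reaction of a 1-amino-3-silyloxybutadiene with an α-substituted acrolein; the diol binds the formyl oxygen and screens one face of the dienophile, which sets the quaternary carbon, the polarised diene bonds its amino-bearing terminus to the α-carbon, and the endo transition state places NMe2 cis to CHO (a centre erased in step 5).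

Step 5
Reactants: 6 (1S,2S)-2-(dimethylamino)-4-(tert-butyldimethylsilyloxy)-1-[2-(tert-butyldimethylsilyloxy)-5-iodophenyl]cyclohex-3-ene-1-carbaldehyde
Product: 9 (4aR,9bR)-9b-(hydroxymethyl)-8-iodo-1,4,4a,9b-tetrahydrodibenzo[b,d]furan-3(2H)-one, via carbinol 7 (not isolated), via enone phenol 8 (not isolated)
Conditions: LiAlH4, Et2O, −78 °C; then 48% aq. HF, MeCN, 0 °C to rt; then K2CO3 (cat.), MeOH, rt
Reagents that add atoms: none
Why: Hydride reduction of the neopentyl aldehyde, acid hydrolysis of the silyl enol ether with β-elimination of dimethylamine to the enone, fluoride cleavage of the aryl silyl ether and 5-exo-trig oxa-Michael addition of the phenol; the five-membered ring can form only on the face that carries the aryl group, so the quaternary centre dictates the cis fusion and the configuration of the O-bearing carbon.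

Step 6
Reactants: 9 (4aR,9bR)-9b-(hydroxymethyl)-8-iodo-1,4,4a,9b-tetrahydrodibenzo[b,d]furan-3(2H)-one
Product: 10 (4aR,9bS)-8-iodo-3-oxo-2,3,4,4a-tetrahydrodibenzo[b,d]furan-9b(1H)-carbaldehyde
Conditions: Dess–Martin periodinane, NaHCO3, CH2Cl2, 0 °C to rt
Reagents that add atoms: none
Why: Dess–Martin oxidation of the neopentyl primary alcohol to a non-enolisable aldehyde under buffered conditions that do not open the β-aryloxy ketone.

Step 7
Reactants: 10 (4aR,9bS)-8-iodo-3-oxo-2,3,4,4a-tetrahydrodibenzo[b,d]furan-9b(1H)-carbaldehyde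
Product: 11 methyl (2Z)-3-[(4aR,9bS)-8-iodo-3-oxo-2,3,4,4a-tetrahydrodibenzo[b,d]furan-9b(1H)-yl]prop-2-enoate
Conditions: (CF3CH2O)2P(O)CH2CO2Me, KN(SiMe3)2, 18-crown-6, THF, −78 °C
Reagents that add atoms: methyl bis(2,2,2-trifluoroethyl)phosphonoacetate COC(=O)CP(=O)(OCC(F)(F)F)OCC(F)(F)F
Why: Still–Gennari olefination: the electron-poor phosphonate and the crown-separated potassium ion make elimination from the kinetic adduct fast and irreversible, which should give the Z-enoate, and the aldehyde reacts far faster than the ketone.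

Step 8
Reactants: 11 methyl (2Z)-3-[(4aR,9bS)-8-iodo-3-oxo-2,3,4,4a-tetrahydrodibenzo[b,d]furan-9b(1H)-yl]prop-2-enoate
Product: 12 methyl (2Z)-3-[(4aR,9bS)-3,3-(ethane-1,2-diyldioxy)-8-iodo-1,2,3,4,4a,9b-hexahydrodibenzo[b,d]furan-9b-yl]prop-2-enoate
Conditions: Me3SiOCH2CH2OSiMe3, Me3SiOSO2CF3 (cat.), CH2Cl2, −78 to −20 °C
Reagents that add atoms: 1,2-bis(trimethylsilyloxy)ethane C[Si](C)(C)OCCO[Si](C)(C)C
Why: Silyl-triflate-catalysed ketalisation protects the ketone without ester exchange or alkene isomerisation; the ketal prevents retro-oxa-Michael opening of the β-aryloxy ketone in the basic steps 10, 12 and 15.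

Step 9
Reactants: 13 propiolic acid; 14 3-bromopropan-1-amine hydrobromide
Product: 15 N-(3-bromopropyl)prop-2-ynamide
Conditions: DCC, N-methylmorpholine, CH2Cl2, 0 °C
Reagents that add atoms: none
Why: Carbodiimide amide coupling with the amine freed in situ from its salt; low temperature and the absence of a nucleophilic catalyst avoid conjugate addition to the ynamide and self-alkylation of the bromoamine.

Step 10
Reactants: 12 methyl (2Z)-3-[(4aR,9bS)-3,3-(ethane-1,2-diyldioxy)-8-iodo-1,2,3,4,4a,9b-hexahydrodibenzo[b,d]furan-9b-yl]prop-2-enoate; 15 N-(3-bromopropyl)prop-2-ynamide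
Product: 16 methyl (2Z)-3-[(4aR,9bS)-8-{3-[(3-bromopropyl)amino]-3-oxoprop-1-yn-1-yl}-3,3-(ethane-1,2-diyldioxy)-1,2,3,4,4a,9b-hexahydrodibenzo[b,d]furan-9b-yl]prop-2-enoate
Conditions: PdCl2(PPh3)2 (5 mol%), CuI (10 mol%), iPr2NEt, THF, rt
Reagents that add atoms: none
Why: Sonogashira coupling; oxidative addition takes place at the aryl iodide at room temperature while the alkyl bromide, the Z-enoate and the ketal are untouched.

Step 11
Reactants: 16 methyl (2Z)-3-[(4aR,9bS)-8-{3-[(3-bromopropyl)amino]-3-oxoprop-1-yn-1-yl}-3,3-(ethane-1,2-diyldioxy)-1,2,3,4,4a,9b-hexahydrodibenzo[b,d]furan-9b-yl]prop-2-enoate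
Product: 17 methyl (2Z)-3-[(4aR,9bS)-8-{(1Z)-3-[(3-bromopropyl)amino]-3-oxoprop-1-en-1-yl}-3,3-(ethane-1,2-diyldioxy)-1,2,3,4,4a,9b-hexahydrodibenzo[b,d]furan-9b-yl]prop-2-enoate
Conditions: H2 (1 atm), Pd on CaCO3 poisoned with Pb(OAc)2, quinoline, EtOAc, rt
Reagents that add atoms: none
Why: Lindlar semi-hydrogenation delivers both hydrogens to one face of the alkyne and should give the Z-cinnamamide; the poisoned catalyst should not reduce the conjugated alkenes or the C–Br bond.

Step 12
Reactants: 17 methyl (2Z)-3-[(4aR,9bS)-8-{(1Z)-3-[(3-bromopropyl)amino]-3-oxoprop-1-en-1-yl}-3,3-(ethane-1,2-diyldioxy)-1,2,3,4,4a,9b-hexahydrodibenzo[b,d]furan-9b-yl]prop-2-enoate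
Product: 18 (2Z)-3-[(4aR,9bS)-8-{(1Z)-3-[(3-bromopropyl)amino]-3-oxoprop-1-en-1-yl}-3,3-(ethane-1,2-diyldioxy)-1,2,3,4,4a,9b-hexahydrodibenzo[b,d]furan-9b-yl]prop-2-enoic acid
Conditions: LiOH, THF/H2O, 0 °C; then 1 M HCl to pH 4, 0 °C
Reagents that add atoms: lithium hydroxide [Li+].[OH-]
Why: Saponification of the methyl ester; at 0 °C hydroxide should attack the ester much faster than the primary bromide, and the ketal keeps the β-aryloxy ketone closed.

Step 13
Reactants: 19 benzyl (3-aminopropyl)carbamate hydrochloride; 20 benzyl bromoacetate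
Product: 22 benzyl N-(tert-butoxycarbonyl)-N-[3-(benzyloxycarbonylamino)propyl]glycinate, via secondary amine 21 (not isolated)
Conditions: Et3N, MeCN, 0 °C to rt (19 in excess); then Boc2O, rt
Reagents that add atoms: di-tert-butyl dicarbonate CC(C)(C)OC(=O)OC(=O)OC(C)(C)C
Why: N-alkylation of the primary amine by the α-bromo ester (excess amine limits double alkylation), followed by carbamate formation on the new secondary amine.

Step 14
Reactants: 22 benzyl N-(tert-butoxycarbonyl)-N-[3-(benzyloxycarbonylamino)propyl]glycinate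
Product: 23 N-(3-aminopropyl)-N-(tert-butoxycarbonyl)glycine
Conditions: H2 (1 atm), 10% Pd on carbon, MeOH, rt
Reagents that add atoms: none
Why: Hydrogenolysis cleaves the benzyl carbamate and the benzyl ester in one operation and leaves the Boc group, giving the free amino acid.

Step 15
Reactants: 18 (2Z)-3-[(4aR,9bS)-8-{(1Z)-3-[(3-bromopropyl)amino]-3-oxoprop-1-en-1-yl}-3,3-(ethane-1,2-diyldioxy)-1,2,3,4,4a,9b-hexahydrodibenzo[b,d]furan-9b-yl]prop-2-enoic acid; 23 N-(3-aminopropyl)-N-(tert-butoxycarbonyl)glycine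
Product: 25 N-[3-({(2Z)-3-[(4aR,9bS)-8-{(1Z)-3-[(3-bromopropyl)amino]-3-oxoprop-1-en-1-yl}-3,3-(ethane-1,2-diyldioxy)-1,2,3,4,4a,9b-hexahydrodibenzo[b,d]furan-9b-yl]prop-2-enoyl}amino)propyl]-N-(tert-butoxycarbonyl)glycine, via succinimidyl ester 24 (not isolated)
Conditions: O-(N-succinimidyl)-N,N,N',N'-tetramethyluronium tetrafluoroborate, iPr2NEt, DMF, 0 °C; then 23, iPr2NEt, DMF/H2O, rt
Reagents that add atoms: none
Why: Amide formation through the N-hydroxysuccinimide active ester, which acylates the primary amine of the unprotected amino acid and leaves its carboxyl free, so no ester has to be cleaved later beside the alkyl bromide.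

Step 16
Reactants: 25 N-[3-({(2Z)-3-[(4aR,9bS)-8-{(1Z)-3-[(3-bromopropyl)amino]-3-oxoprop-1-en-1-yl}-3,3-(ethane-1,2-diyldioxy)-1,2,3,4,4a,9b-hexahydrodibenzo[b,d]furan-9b-yl]prop-2-enoyl}amino)propyl]-N-(tert-butoxycarbonyl)glycine
Product: 27 the 20-membered bis-Z macrocycle of the target (4aR,9bS) carrying a tert-butyl carbamate on the central nitrogen and an ethylene ketal at C3, via phthalimidyl ester 26 (not isolated)
Conditions: N-hydroxyphthalimide, iPrN=C=NiPr, DMAP (cat.), THF, rt; then syringe-pump addition to NiBr2(MeOCH2CH2OMe) (20 mol%), 4,4'-di-tert-butyl-2,2'-bipyridine (24 mol%), Zn dust (3 equiv), N,N-dimethylacetamide, 2 mM final, 30 °C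
Reagents that add atoms: none
Why: Proposed new method: Zn reduces the NiBr2–bipyridine precatalyst to low-valent nickel, which transfers one electron to the phthalimidyl ester of 26; the radical anion fragments to phthalimide anion, CO2 and the carbamate-stabilised α-amino radical at the glycine CH2, while the terminal C–Br bond adds oxidatively to nickel, the alkylnickel captures the radical and the dialkyl trivalent nickel forms the N–CH2–CH2 bond by reductive elimination. The closest known reaction type is the intermolecular nickel-catalysed reductive cross-electrophile coupling of N-hydroxyphthalimide esters with unactivated primary alkyl bromides and, for ring formation by a decarboxylatively generated α-amino radical, the decarboxylative radical macrocyclisation of peptides. The 20-membered ring is closed end to end, chain terminus onto chain terminus through a 21-membered nickelacycle that contracts on reductive elimination, and no stereocentre is formed. Ring closure must win over oligomerisation, which slow addition to 2 mM and the fold imposed by the two Z-alkenes on the rigid cis-fused tricycle should secure; the carbon radical and the alkylnickel must also ignore the conjugated alkenes, which the trans secondary amides should secure by holding each chain away from its own acrylamide (attack would need an eight- or nine-membered transition state from the glycine carbon and a cis amide from the bromopropyl carbon). No light is used, so the Z-alkenes are not exposed to sensitised isomerisation, and the ketal, the Boc group and both amides are inert to Zn and nickel.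

Step 17
Reactants: 27 the N-Boc, C3-ethylene-ketal macrocycle
Product: 28 CNP0159470.1, the (4aR,9bS) 20-membered bis-Z spermidine macrolactam with free ketone and free secondary amine
Conditions: CF3CO2H/H2O (9:1), 0 °C to rt; then aq. NaHCO3
Reagents that add atoms: water O
Why: Acidolysis removes the Boc group (as isobutene and CO2) and hydrolyses the dioxolane to the ketone in one operation; the Z-enamides are stable to acid, C9b is quaternary, and C4a can only reclose cis.

**Compound list**

1 | 1-(2-hydroxy-5-iodophenyl)ethan-1-one | CC(=O)c1cc(I)ccc1O | starting material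
2 | 1-[2-(tert-butyldimethylsilyloxy)-5-iodophenyl]ethan-1-one | CC(=O)c1cc(I)ccc1O[Si](C)(C)C(C)(C)C | intermediate
3 | tert-butyl[4-iodo-2-(prop-1-en-2-yl)phenoxy]dimethylsilane | C=C(C)c1cc(I)ccc1O[Si](C)(C)C(C)(C)C | intermediate
4 | 2-[2-(tert-butyldimethylsilyloxy)-5-iodophenyl]prop-2-enal | C=C(C=O)c1cc(I)ccc1O[Si](C)(C)C(C)(C)C | intermediate
5 | (E)-3-(tert-butyldimethylsilyloxy)-N,N-dimethylbuta-1,3-dien-1-amine | CN(C)/C=C/C(=C)O[Si](C)(C)C(C)(C)C | starting material
6 | (1S,2S)-2-(dimethylamino)-4-(tert-butyldimethylsilyloxy)-1-[2-(tert-butyldimethylsilyloxy)-5-iodophenyl]cyclohex-3-ene-1-carbaldehyde (NMe2 cis to CHO) | CN(C)[C@H]1C=C(O[Si](C)(C)C(C)(C)C)CC[C@]1(C=O)c2cc(I)ccc2O[Si](C)(C)C(C)(C)C | intermediate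
7 | [(1S,2S)-2-(dimethylamino)-4-(tert-butyldimethylsilyloxy)-1-[2-(tert-butyldimethylsilyloxy)-5-iodophenyl]cyclohex-3-en-1-yl]methanol | CN(C)[C@H]1C=C(O[Si](C)(C)C(C)(C)C)CC[C@]1(CO)c2cc(I)ccc2O[Si](C)(C)C(C)(C)C | intermediate
8 | (R)-4-(2-hydroxy-5-iodophenyl)-4-(hydroxymethyl)cyclohex-2-en-1-one | O=C1CC[C@](CO)(c2cc(I)ccc2O)C=C1 | intermediate
9 | (4aR,9bR)-9b-(hydroxymethyl)-8-iodo-1,4,4a,9b-tetrahydrodibenzo[b,d]furan-3(2H)-one (cis-fused) | O=C1CC[C@]2(CO)c3cc(I)ccc3O[C@@H]2C1 | intermediate
10 | (4aR,9bS)-8-iodo-3-oxo-2,3,4,4a-tetrahydrodibenzo[b,d]furan-9b(1H)-carbaldehyde | O=C1CC[C@]2(C=O)c3cc(I)ccc3O[C@@H]2C1 | intermediate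
11 | methyl (2Z)-3-[(4aR,9bS)-8-iodo-3-oxo-2,3,4,4a-tetrahydrodibenzo[b,d]furan-9b(1H)-yl]prop-2-enoate | O=C1CC[C@]2(/C=C\C(=O)OC)c3cc(I)ccc3O[C@@H]2C1 | intermediate
12 | ethylene ketal of 11 | C1COC2(O1)CC[C@]3(/C=C\C(=O)OC)c4cc(I)ccc4O[C@@H]3C2 | intermediate
13 | propiolic acid | C#CC(=O)O | starting material
14 | 3-bromopropan-1-amine hydrobromide | NCCCBr.Br | starting material
15 | N-(3-bromopropyl)prop-2-ynamide | C#CC(=O)NCCCBr | intermediate
16 | aryl propiolamide (8-alkynyl, Z-enoate, ketal) | C1COC2(O1)CC[C@]3(/C=C\C(=O)OC)c4cc(C#CC(=O)NCCCBr)ccc4O[C@@H]3C2 | intermediate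
17 | bis-Z ester (Z-cinnamamide, Z-enoate, ketal) | C1COC2(O1)CC[C@]3(/C=C\C(=O)OC)c4cc(/C=C\C(=O)NCCCBr)ccc4O[C@@H]3C2 | intermediate
18 | bis-Z acid | C1COC2(O1)CC[C@]3(/C=C\C(=O)O)c4cc(/C=C\C(=O)NCCCBr)ccc4O[C@@H]3C2 | intermediate
19 | benzyl (3-aminopropyl)carbamate hydrochloride | NCCCNC(=O)OCc1ccccc1.Cl | starting material
20 | benzyl bromoacetate | BrCC(=O)OCc1ccccc1 | starting material
21 | benzyl N-[3-(benzyloxycarbonylamino)propyl]glycinate | O=C(OCc1ccccc1)NCCCNCC(=O)OCc1ccccc1 | intermediate
22 | benzyl N-(tert-butoxycarbonyl)-N-[3-(benzyloxycarbonylamino)propyl]glycinate | O=C(OCc1ccccc1)NCCCN(CC(=O)OCc1ccccc1)C(=O)OC(C)(C)C | intermediate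
23 | N-(3-aminopropyl)-N-(tert-butoxycarbonyl)glycine | NCCCN(CC(=O)O)C(=O)OC(C)(C)C | intermediate
24 | N-succinimidyl ester of 18 | C1COC2(O1)CC[C@]3(/C=C\C(=O)ON5C(=O)CCC5=O)c4cc(/C=C\C(=O)NCCCBr)ccc4O[C@@H]3C2 | intermediate
25 | seco acid (glycine acid arm and bromopropyl arm) | C1COC2(O1)CC[C@]3(/C=C\C(=O)NCCCN(CC(=O)O)C(=O)OC(C)(C)C)c4cc(/C=C\C(=O)NCCCBr)ccc4O[C@@H]3C2 | intermediate
26 | N-phthalimidyl ester of 25 | C1COC2(O1)CC[C@]3(/C=C\C(=O)NCCCN(CC(=O)ON5C(=O)c6ccccc6C5=O)C(=O)OC(C)(C)C)c4cc(/C=C\C(=O)NCCCBr)ccc4O[C@@H]3C2 | intermediate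
27 | N-Boc, C3-ethylene-ketal macrocycle (4aR,9bS; both alkenes Z) | C1COC5(O1)CC[C@]23/C=C\C(=O)NCCCN(C(=O)OC(C)(C)C)CCCCNC(=O)/C=C\c4ccc(c2c4)O[C@@H]3C5 | intermediate
28 | CNP0159470.1 (4aR,9bS; both alkenes Z) | O=C1CC[C@]23/C=C\C(=O)NCCCNCCCCNC(=O)/C=C\c4ccc(c2c4)O[C@@H]3C1 | target

**Step count and risks**

Total steps: 17. Longest linear sequence: 14 (steps 1–8, 10–12, 15–17).

Steps most likely to fail:

1. Step 16 (Proposed new method). Oligomerisation, premature reduction of the C–Br bond or hydrogen-atom capture by the α-amino radical may outrun ring closure. The fallback closes the ring by macrolactamisation, which is known chemistry. It sets out from 12. Propiolic acid 13 is coupled (DCC, CH2Cl2, 0 °C) with commercial tert-butyl (4-aminobutyl){3-[(tert-butoxycarbonyl)amino]propyl}carbamate (NCCCCN(CCCNC(=O)OC(C)(C)C)C(=O)OC(C)(C)C) to give the bis-Boc-spermidine propiolamide F1. Sonogashira coupling of F1 with 12 under the conditions of step 10 gives the aryl alkyne F2, and Lindlar semi-hydrogenation gives the bis-Z ester F3. LiOH gives the acid F4, and pentafluorophenol with a carbodiimide gives the pentafluorophenyl ester F5. CF3CO2H/H2O removes both Boc groups and the ketal to give the bis-ammonium salt F6. This is added slowly to iPr2NEt in MeCN at high dilution, where the primary amine, the more reactive nucleophile toward the active ester, should close the 20-membered lactam. The route is rejoined at 28.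

2. Step 4. Poor facial selectivity or low reactivity of the hindered 2-arylacrolein under hydrogen-bond catalysis. The fallback is a racemic synthesis with resolution. It sets out from 4 and 5: the uncatalysed cycloaddition (toluene, rt) gives the racemic cycloadduct F7, the sequence of step 5 gives the racemic cis-fused keto alcohol F8, and preparative chromatography on a chiral stationary phase separates the enantiomers. The route is rejoined at 9.

3. Step 11. Over-reduction to the saturated amide or Z-to-E isomerisation on the catalyst surface. The fallback brings the Z-alkene in preformed by a stereoretentive Suzuki–Miyaura coupling. It sets out from 12 and bypasses steps 9–11. Hydroiodination of 13 (NaI, AcOH, 70 °C) gives (Z)-3-iodoacrylic acid F9, and carbodiimide coupling with 14 gives (Z)-N-(3-bromopropyl)-3-iodoacrylamide F10. Miyaura borylation of 12 (bis(pinacolato)diboron, PdCl2[Ph2P(C5H4)Fe(C5H4)PPh2], KOAc, dioxane, 80 °C) gives the arylboronate F11. Coupling of F11 with F10 (Pd(PPh3)4, K3PO4, THF/H2O, rt) should retain the alkene geometry. The route is rejoined at 17.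

**Further compounds**

F1 | step 16 | N-{4-[(tert-butoxycarbonyl){3-[(tert-butoxycarbonyl)amino]propyl}amino]butyl}prop-2-ynamide | C#CC(=O)NCCCCN(CCCNC(=O)OC(C)(C)C)C(=O)OC(C)(C)C
F2 | step 16 | aryl propiolamide bearing the bis-Boc-spermidine chain (Z-enoate, ketal) | C1COC2(O1)CC[C@]3(/C=C\C(=O)OC)c4cc(C#CC(=O)NCCCCN(CCCNC(=O)OC(C)(C)C)C(=O)OC(C)(C)C)ccc4O[C@@H]3C2
F3 | step 16 | bis-Z methyl ester bearing the bis-Boc-spermidine chain | C1COC2(O1)CC[C@]3(/C=C\C(=O)OC)c4cc(/C=C\C(=O)NCCCCN(CCCNC(=O)OC(C)(C)C)C(=O)OC(C)(C)C)ccc4O[C@@H]3C2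
F4 | step 16 | bis-Z acid bearing the bis-Boc-spermidine chain | C1COC2(O1)CC[C@]3(/C=C\C(=O)O)c4cc(/C=C\C(=O)NCCCCN(CCCNC(=O)OC(C)(C)C)C(=O)OC(C)(C)C)ccc4O[C@@H]3C2
F5 | step 16 | pentafluorophenyl ester of F4 | C1COC2(O1)CC[C@]3(/C=C\C(=O)Oc5c(F)c(F)c(F)c(F)c5F)c4cc(/C=C\C(=O)NCCCCN(CCCNC(=O)OC(C)(C)C)C(=O)OC(C)(C)C)ccc4O[C@@H]3C2
F6 | step 16 | deprotected keto diamine pentafluorophenyl ester, bis(trifluoroacetate) salt | O=C1CC[C@]2(/C=C\C(=O)Oc5c(F)c(F)c(F)c(F)c5F)c3cc(/C=C\C(=O)NCCCCNCCCN)ccc3O[C@@H]2C1.OC(=O)C(F)(F)F.OC(=O)C(F)(F)F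
F7 | step 4 | racemic cycloadduct (both enantiomers of 6, NMe2 cis to CHO) | CN(C)[C@H]1C=C(O[Si](C)(C)C(C)(C)C)CC[C@]1(C=O)c2cc(I)ccc2O[Si](C)(C)C(C)(C)C.CN(C)[C@@H]1C=C(O[Si](C)(C)C(C)(C)C)CC[C@@]1(C=O)c2cc(I)ccc2O[Si](C)(C)C(C)(C)C
F8 | step 4 | racemic cis-fused keto alcohol (both enantiomers of 9) | O=C1CC[C@]2(CO)c3cc(I)ccc3O[C@@H]2C1.O=C1CC[C@@]2(CO)c3cc(I)ccc3O[C@H]2C1
F9 | step 11 | (Z)-3-iodoacrylic acid | OC(=O)/C=C\I
F10 | step 11 | (Z)-N-(3-bromopropyl)-3-iodoacrylamide | BrCCCNC(=O)/C=C\I
F11 | step 11 | pinacol arylboronate from 12 (Z-enoate, ketal) | C1COC2(O1)CC[C@]3(/C=C\C(=O)OC)c4cc(B5OC(C)(C)C(C)(C)O5)ccc4O[C@@H]3C2
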